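A direct plan would take the six-membered ring from an arene: benzyl acetate A1 would be cis-dihydroxylated by a toluene-dioxygenase whole-cell culture to the diene diol A2, the trisubstituted alkene epoxidised under hydroxyl direction to the epoxy diol A3, the diol closed to the cyclic sulfate A4, and A4 opened twice by benzoate before acid methanolysis.
Such a plan would waste no steps on low-complexity operations; its cost would lie in unproven selectivity in three of its four flasks.
The enzymatic arene dihydroxylation would be weak: it would be the only source of absolute configuration, a dilute fermentation on the ester A1 that host esterases can cleave, and its diene diol A2 aromatises easily.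
The hydroxyl-directed epoxidation would be weak: it would have to pick one of two alkenes and one face of the labile diene A2, so C1 and C6 would rest on a conformational argument alone.
The closing benzoate cascade on A4 would be weakest: it would need SN2 rather than SN2′ attack on an allylic cyclic sulfate, attack at C6 rather than C4 or C1 of a vinyl epoxide, sulfate hydrolysis and acetate-over-benzoate methanolysis in one flask, with acyl migration possible throughout; this is the operation one would least like to run on late material.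

Plan of the new route
The target's C7(H2OH)–C1–C6(OBz)–C5=C4 is read as a 4-pentenal (Claisen) retron: the C1–C6 bond is cut and the C7 oxygen is rejoined to C4. The carbocycle thereby becomes a 3,4-dihydro-2H-pyran, a 2-alkoxyglycal of D-glucose with an (E)-2-benzoyloxyvinyl arm on sugar C5.
The feature that allows this is the quaternary carbinol C1 with its one-carbon oxygenated branch, next to the allylic benzoate carbon C6 and two bonds from C4=C5. C2 and C3 of the target are C3 and C4 of D-glucose.
Order of rings: the pyran ring comes first, supplied by D-glucose; the cyclohexene arises last, in the step that opens the pyran.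
No arene is oxidised, no alkene face is chosen by a directing group, and no benzoate enters by substitution at an allylic carbon. Both benzoates are in place before the carbocycle exists, C1 and C6 are set together by one sigmatropic transition state, and the late steps are a reduction and an acidolysis.

Key step: step 8

Remark on numbering: carbocycles carry target numbers (C1 quaternary, C2 CHOH, C3 CHOBz, C4=C5, C6 CHOBz, C7 the CH2OH carbon). Pyranoid intermediates carry heptose numbers, written "sugar C1–C7". The two are related by sugar C1→C7, C2→C1, C3→C2, C4→C3, C5→C4, C6→C5, C7→C6.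
Assumption: phenyl 4,6-O-benzylidene-1-thio-β-D-glucopyranoside and 2-(dichloromethyl)-4,4,5,5-tetramethyl-1,3,2-dioxaborolane are taken as commercial.

Step 1
Reactants: 1 phenyl 4,6-O-[(R)-benzylidene]-1-thio-β-D-glucopyranoside
Product: 2 phenyl 4,6-O-[(R)-benzylidene]-2,3-di-O-(4-methoxybenzyl)-1-thio-β-D-glucopyranoside
Conditions: NaH (2.6 equiv), 4-methoxybenzyl chloride (2.4 equiv), Bu4NI (cat.), DMF, 0 °C → rt
Reagents that add atoms: 4-methoxybenzyl chloride (COc1ccc(CCl)cc1)
Why: Williamson etherification of the two free secondary hydroxyls; thioglycoside and benzylidene acetal are inert to alkoxide, and no stereocentre is touched.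

Step 2
Reactants: 2 phenyl 4,6-O-[(R)-benzylidene]-2,3-di-O-(4-methoxybenzyl)-1-thio-β-D-glucopyranoside
Product: 3 phenyl 2,3-di-O-(4-methoxybenzyl)-1-thio-β-D-glucopyranoside
Conditions: TsOH·H2O (0.1 equiv), MeOH/CH2Cl2 (3:1), rt; Et3N quench
Reagents that add atoms: none
Why: Acid-catalysed transacetalisation to methanol should remove the benzylidene group, while 4-methoxybenzyl ethers and the thioglycoside survive catalytic sulfonic acid at room temperature.

Step 3
Reactants: 3 phenyl 2,3-di-O-(4-methoxybenzyl)-1-thio-β-D-glucopyranoside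
Product: 4 phenyl 2,3-di-O-(4-methoxybenzyl)-1-thio-β-D-gluco-hexodialdo-1,5-pyranoside (C6 aldehyde; 4-OH free)
Conditions: TEMPO (0.2 equiv), PhI(OAc)2 (1.2 equiv), CH2Cl2, 0 °C → rt; used crude
Reagents that add atoms: none
Why: Oxoammonium oxidation is selective for the primary over the secondary alcohol and is routinely run on thioglycosides; the medium is non-basic, so sugar C5 should not epimerise and the β-hydroxyl should not be eliminated.

Step 4
Reactants: 4 phenyl 2,3-di-O-(4-methoxybenzyl)-1-thio-β-D-gluco-hexodialdo-1,5-pyranoside; 5 2-(dichloromethyl)-4,4,5,5-tetramethyl-1,3,2-dioxaborolane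
Product: 6 phenyl (6E)-6,7-dideoxy-2,3-di-O-(4-methoxybenzyl)-7-(4,4,5,5-tetramethyl-1,3,2-dioxaborolan-2-yl)-1-thio-β-D-gluco-hept-6-enopyranoside (4-OH free)
Conditions: CrCl2 (8 equiv), LiI (4 equiv), 5 (2 equiv), THF, rt
Reagents that add atoms: none
Why: Takai–Utimoto olefination, in which the geminal dichromium species formed from 5 and divalent chromium adds to the aldehyde and eliminates to the (E)-alkenylboronate; the reagent tolerates free hydroxyl and sulfide and is non-basic, so sugar C5 keeps its configuration, and the E geometry set here later fixes C6.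

Step 5
Reactants: 6 phenyl (6E)-6,7-dideoxy-2,3-di-O-(4-methoxybenzyl)-7-(4,4,5,5-tetramethyl-1,3,2-dioxaborolan-2-yl)-1-thio-β-D-gluco-hept-6-enopyranoside; 7 benzoyl chloride
Product: 9 potassium [(6E)-phenyl 4-O-benzoyl-6,7-dideoxy-2,3-di-O-(4-methoxybenzyl)-1-thio-β-D-gluco-hept-6-enopyranosid-7-yl]trifluoroborate, via 4-O-benzoyl pinacol boronate 8 (not isolated)
Conditions: 7 (1.5 equiv), pyridine, DMAP (0.1 equiv), CH2Cl2, 0 °C → rt; evaporate; KHF2 (4.5 equiv), MeOH/H2O, rt; extract salt into acetone
Reagents that add atoms: potassium hydrogen difluoride (F.[F-].[K+])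
Why: DMAP-catalysed acylation of the only free hydroxyl places the future C3 benzoate; exchange of pinacol for fluoride then gives the trifluoroborate needed for the copper coupling, and esters, ethers and thioglycoside are stable to both operations.

Step 6
Reactants: 9 potassium [(6E)-phenyl 4-O-benzoyl-6,7-dideoxy-2,3-di-O-(4-methoxybenzyl)-1-thio-β-D-gluco-hept-6-enopyranosid-7-yl]trifluoroborate; 10 benzoic acid
Product: 11 phenyl (6E)-4,7-di-O-benzoyl-6-deoxy-2,3-di-O-(4-methoxybenzyl)-1-thio-β-D-gluco-hept-6-enopyranoside (E-enol benzoate at sugar C6=C7)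
Conditions: 10 (2 equiv), CuBr (0.2 equiv), DMAP (0.4 equiv), 4 Å MS, O2 (1 atm), MeCN, 60 °C
Reagents that add atoms: none
Why: Chan–Lam-type oxidative C–O coupling, in which the alkenyl group passes from boron to a divalent copper benzoate and, after oxidation to trivalent copper, C–O reductive elimination gives the enol ester with retention of the E geometry; this coupling is established for alkenyltrifluoroborates with aromatic carboxylic acids.

Step 7
Reactants: 11 phenyl (6E)-4,7-di-O-benzoyl-6-deoxy-2,3-di-O-(4-methoxybenzyl)-1-thio-β-D-gluco-hept-6-enopyranoside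
Product: 13 (6E)-1,5-anhydro-4,7-di-O-benzoyl-6-deoxy-2,3-di-O-(4-methoxybenzyl)-D-arabino-hepta-1,6-dienitol, via anomeric S-oxide 12 (not isolated)
Conditions: mCPBA (1.05 equiv), CH2Cl2, −78 °C; aq. NaHCO3/Na2S2O3 wash; toluene, solid NaHCO3, 110 °C
Reagents that add atoms: none
Why: Sulfide oxidation at low temperature should leave the electron-poor enol benzoate alone, and thermal syn-elimination of the sulfoxide then removes benzenesulfenic acid across sugar C1–C2, where H-2 (cis to the equatorial sulfinyl group) is the only β-hydrogen; this gives the 2-alkoxyglycal without touching sugar C3–C5.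

Step 8
Reactants: 13 (6E)-1,5-anhydro-4,7-di-O-benzoyl-6-deoxy-2,3-di-O-(4-methoxybenzyl)-D-arabino-hepta-1,6-dienitol
Product: 14 (1R,2S,3R,6S)-3,6-bis(benzoyloxy)-1,2-bis[(4-methoxybenzyl)oxy]cyclohex-4-ene-1-carbaldehyde (target numbering; C1–O and C2–O on one face; both benzoates and the formyl group on the other)
Conditions: o-dichlorobenzene (0.02 M, degassed), 2,6-di-tert-butyl-4-methylpyridine (0.2 equiv), BHT (cat.), sealed tube, 190–200 °C
Reagents that add atoms: none
Why: On heating, the allyl vinyl ether array sugar C2=C1–O5–C5–C6=C7 of 13 should undergo a concerted suprafacial [3,3] sigmatropic (Claisen) shift in which the O5–C5 bond breaks as the C2–C7 bond forms and the ring oxygen becomes the formyl oxygen; the closest known reaction type is the thermal Claisen carbocyclisation of 2-alkenyl-3,4-dihydro-2H-pyrans and C5-vinyl glycals to cyclohex-3-enecarbaldehydes. The cyclohexene closes by this single C–C bond across the dihydropyran, sugar C2 and C5 being bridged through C6–C7 in a bicyclo[2.2.2]-like transition state that forces the six reacting atoms into a boat and leaves the new double bond at C4=C5. The quaternary centre C1 is controlled by the sugar C5 stereocentre, which is consumed: the alkenyl arm can bond only to the enol-ether face on which it stands, the face that also carries O3, so C1–O ends cis to C2–O and the formyl carbon trans to it. C6 is controlled by the E geometry of the enol benzoate, since in the enforced boat the E substituent of sugar C7 ends cis to the formyl group and trans to C1–O, on the face of the C3 benzoate. The step needs periselectivity for the concerted path over ionisation of the allylic C5–O5 bond and over allylic acyloxy shifts, which the non-polar buffered medium and the ether rather than ester group at O3 should secure, and it needs the half-chair with an axial C5 arm, which allylic 1,2-strain between the 2- and 3-alkoxy groups favours. The aldehyde formed has no α-hydrogen, so it can neither enolise nor eliminate the β-benzoate.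

Step 9
Reactants: 14 (1R,2S,3R,6S)-3,6-bis(benzoyloxy)-1,2-bis[(4-methoxybenzyl)oxy]cyclohex-4-ene-1-carbaldehyde
Product: 15 (1R,2S,3R,6S)-1-(hydroxymethyl)-1,2-bis[(4-methoxybenzyl)oxy]cyclohex-4-ene-3,6-diyl dibenzoate (target numbering)
Conditions: NaBH4 (1.5 equiv), CeCl3·7H2O (1 equiv), MeOH/THF, −40 °C; AcOH quench
Reagents that add atoms: none
Why: Luche-type borohydride reduction of a non-enolisable neopentyl aldehyde; benzoates are not reduced, and the low temperature and acidic quench should keep the C6 benzoate from migrating to the new primary hydroxyl.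

Step 10
Reactants: 15 (1R,2S,3R,6S)-1-(hydroxymethyl)-1,2-bis[(4-methoxybenzyl)oxy]cyclohex-4-ene-3,6-diyl dibenzoate
Product: 16 (1S,2S,3R,6S)-1-(hydroxymethyl)cyclohex-4-ene-1,2,3,6-tetrol 3,6-dibenzoate (target)
Conditions: CF3CO2H/CH2Cl2 (1:9), anisole (10 equiv), 0 °C; toluene co-evaporation
Reagents that add atoms: none
Why: Acidolysis of both 4-methoxybenzyl ethers by loss of the benzylic cation, which anisole traps by Friedel–Crafts alkylation; benzoates are inert to the acid, no C–O bond of the ring is broken, and the non-basic medium should prevent acyl migration among the three free hydroxyls.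

Compound list
1 | phenyl 4,6-O-[(R)-benzylidene]-1-thio-β-D-glucopyranoside | c1ccccc1[C@@H]1OC[C@H]2O[C@@H](Sc3ccccc3)[C@H](O)[C@@H](O)[C@@H]2O1 | starting material
2 | phenyl 4,6-O-[(R)-benzylidene]-2,3-di-O-(4-methoxybenzyl)-1-thio-β-D-glucopyranoside | c1ccccc1[C@@H]1OC[C@H]2O[C@@H](Sc3ccccc3)[C@H](OCc3ccc(OC)cc3)[C@@H](OCc3ccc(OC)cc3)[C@@H]2O1 | intermediate
3 | phenyl 2,3-di-O-(4-methoxybenzyl)-1-thio-β-D-glucopyranoside | OC[C@H]1O[C@@H](Sc2ccccc2)[C@H](OCc2ccc(OC)cc2)[C@@H](OCc2ccc(OC)cc2)[C@@H]1O | intermediate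
4 | phenyl 2,3-di-O-(4-methoxybenzyl)-1-thio-β-D-gluco-hexodialdo-1,5-pyranoside | O=C[C@H]1O[C@@H](Sc2ccccc2)[C@H](OCc2ccc(OC)cc2)[C@@H](OCc2ccc(OC)cc2)[C@@H]1O | intermediate
5 | 2-(dichloromethyl)-4,4,5,5-tetramethyl-1,3,2-dioxaborolane | ClC(Cl)B1OC(C)(C)C(C)(C)O1 | starting material
6 | phenyl (6E)-6,7-dideoxy-2,3-di-O-(4-methoxybenzyl)-7-(4,4,5,5-tetramethyl-1,3,2-dioxaborolan-2-yl)-1-thio-β-D-gluco-hept-6-enopyranoside | CC1(C)OB(/C=C/[C@H]2O[C@@H](Sc3ccccc3)[C@H](OCc3ccc(OC)cc3)[C@@H](OCc3ccc(OC)cc3)[C@@H]2O)OC1(C)C | intermediate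
7 | benzoyl chloride | O=C(Cl)c1ccccc1 | starting material
8 | 4-O-benzoate of 6 | CC1(C)OB(/C=C/[C@H]2O[C@@H](Sc3ccccc3)[C@H](OCc3ccc(OC)cc3)[C@@H](OCc3ccc(OC)cc3)[C@@H]2OC(=O)c2ccccc2)OC1(C)C | intermediate
9 | potassium [(6E)-phenyl 4-O-benzoyl-6,7-dideoxy-2,3-di-O-(4-methoxybenzyl)-1-thio-β-D-gluco-hept-6-enopyranosid-7-yl]trifluoroborate | [K+].F[B-](F)(F)/C=C/[C@H]1O[C@@H](Sc2ccccc2)[C@H](OCc2ccc(OC)cc2)[C@@H](OCc2ccc(OC)cc2)[C@@H]1OC(=O)c1ccccc1 | intermediate
10 | benzoic acid | OC(=O)c1ccccc1 | starting material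
11 | phenyl (6E)-4,7-di-O-benzoyl-6-deoxy-2,3-di-O-(4-methoxybenzyl)-1-thio-β-D-gluco-hept-6-enopyranoside | O=C(O/C=C/[C@H]1O[C@@H](Sc2ccccc2)[C@H](OCc2ccc(OC)cc2)[C@@H](OCc2ccc(OC)cc2)[C@@H]1OC(=O)c1ccccc1)c1ccccc1 | intermediate
12 | S-oxide of 11 (mixture at sulfur) | O=C(O/C=C/[C@H]1O[C@@H](S(=O)c2ccccc2)[C@H](OCc2ccc(OC)cc2)[C@@H](OCc2ccc(OC)cc2)[C@@H]1OC(=O)c1ccccc1)c1ccccc1 | intermediate
13 | (6E)-1,5-anhydro-4,7-di-O-benzoyl-6-deoxy-2,3-di-O-(4-methoxybenzyl)-D-arabino-hepta-1,6-dienitol | O=C(O/C=C/[C@H]1OC=C(OCc2ccc(OC)cc2)[C@@H](OCc2ccc(OC)cc2)[C@@H]1OC(=O)c1ccccc1)c1ccccc1 | intermediate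
14 | (1R,2S,3R,6S)-3,6-bis(benzoyloxy)-1,2-bis[(4-methoxybenzyl)oxy]cyclohex-4-ene-1-carbaldehyde (target numbering) | O=C(O[C@H]1C=C[C@@H](OC(=O)c2ccccc2)[C@H](OCc2ccc(OC)cc2)[C@@]1(OCc2ccc(OC)cc2)C=O)c1ccccc1 | intermediate
15 | (1R,2S,3R,6S)-1-(hydroxymethyl)-1,2-bis[(4-methoxybenzyl)oxy]cyclohex-4-ene-3,6-diyl dibenzoate (target numbering) | O=C(O[C@H]1C=C[C@@H](OC(=O)c2ccccc2)[C@H](OCc2ccc(OC)cc2)[C@@]1(OCc2ccc(OC)cc2)CO)c1ccccc1 | intermediate
16 | (1S,2S,3R,6S)-1-(hydroxymethyl)cyclohex-4-ene-1,2,3,6-tetrol 3,6-dibenzoate | O=C(O[C@H]1C=C[C@@H](OC(=O)c2ccccc2)[C@H](O)[C@@]1(O)CO)c1ccccc1 | target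

Total step count: 10
Longest linear sequence: 10 steps (1 → 16; 5, 7 and 10 are purchased)

Steps most likely to fail

Step 8. The rearrangement may be overtaken by thermal decomposition (ionisation of the allylic C–O bond, allylic benzoate shifts, loss of benzoic acid) or may stall at a temperature the esters tolerate. The fallback makes the same bond in the ester-enolate (Ireland–Claisen) manifold, which runs below 100 °C. It sets out from 11. NBS in wet acetone would hydrolyse the thioglycoside to the hemiacetal (6E)-4,7-di-O-benzoyl-6-deoxy-2,3-di-O-(4-methoxybenzyl)-D-gluco-hept-6-enopyranose F1, and Dess–Martin periodinane would oxidise it to the 1,5-lactone F2. LiN(SiMe3)2 added to the lactone and premixed Me3SiCl/Et3N in THF at −78 °C would give the trimethylsilyl ketene acetal F3, the in-situ silylation limiting β-elimination of the 3-alkoxy group. Warming to 60–80 °C should bring about the [3,3] shift through the same enforced boat, and aqueous work-up would give (1R,2S,3R,6S)-3,6-bis(benzoyloxy)-1,2-bis[(4-methoxybenzyl)oxy]cyclohex-4-ene-1-carboxylic acid F4. BH3·THF at 0 °C reduces the acid faster than the benzoates or the hindered ring alkene, and the route is rejoined at 15.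

Step 7. The syn-elimination may be incomplete, because the H2–C2–C1–S array has to twist into coplanarity, and the sulfenic acid may add back to the electron-rich enol ether. The fallback replaces the thermal syn-elimination by a base-induced anti-elimination. It sets out from 11. ICl (1.05 equiv) in CH2Cl2 at −78 °C would convert the thioglycoside directly into the α-glycosyl chloride (6E)-4,7-di-O-benzoyl-6-deoxy-2,3-di-O-(4-methoxybenzyl)-α-D-gluco-hept-6-enopyranosyl chloride F5. DBU in DMF at 60 °C should then remove HCl across sugar C1–C2, where the axial chlorine and axial H-2 are antiperiplanar, and the route is rejoined at 13.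

Step 6. The copper catalyst may be inhibited by the thioether, and the alkenyltrifluoroborate may protodeboronate or partly lose its E geometry. The fallback forms the vinylic C–O bond from an electrophilic alkenyl partner instead. It sets out from 4. Takai olefination with CHI3/CrCl2 in THF would give the (E)-alkenyl iodide phenyl (6E)-6,7-dideoxy-7-iodo-2,3-di-O-(4-methoxybenzyl)-1-thio-β-D-gluco-hept-6-enopyranoside F6, and benzoyl chloride in pyridine its 4-O-benzoate F7. An Ullmann-type coupling with CsO2CPh, catalysed by CuI and 3,4,7,8-tetramethyl-1,10-phenanthroline in toluene at 90 °C, would then give the enol benzoate. These conditions are established for the stereoretentive coupling of alkenyl iodides with alcohols, so their use with a carboxylate is an extrapolation. The route is rejoined at 11.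

Further compounds
F1 | step 8 | (6E)-4,7-di-O-benzoyl-6-deoxy-2,3-di-O-(4-methoxybenzyl)-D-gluco-hept-6-enopyranose (anomer mixture) | O=C(O/C=C/[C@H]1OC(O)[C@H](OCc2ccc(OC)cc2)[C@@H](OCc2ccc(OC)cc2)[C@@H]1OC(=O)c1ccccc1)c1ccccc1
F2 | step 8 | (6E)-4,7-di-O-benzoyl-6-deoxy-2,3-di-O-(4-methoxybenzyl)-D-gluco-hept-6-enono-1,5-lactone | O=C(O/C=C/[C@H]1OC(=O)[C@H](OCc2ccc(OC)cc2)[C@@H](OCc2ccc(OC)cc2)[C@@H]1OC(=O)c1ccccc1)c1ccccc1
F3 | step 8 | trimethylsilyl ketene acetal of F2 (1-O-trimethylsilyl enol ether, sugar C1=C2) | O=C(O/C=C/[C@H]1OC(O[Si](C)(C)C)=C(OCc2ccc(OC)cc2)[C@@H](OCc2ccc(OC)cc2)[C@@H]1OC(=O)c1ccccc1)c1ccccc1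
F4 | step 8 | (1R,2S,3R,6S)-3,6-bis(benzoyloxy)-1,2-bis[(4-methoxybenzyl)oxy]cyclohex-4-ene-1-carboxylic acid (target numbering) | O=C(O[C@H]1C=C[C@@H](OC(=O)c2ccccc2)[C@H](OCc2ccc(OC)cc2)[C@@]1(OCc2ccc(OC)cc2)C(=O)O)c1ccccc1
F5 | step 7 | (6E)-4,7-di-O-benzoyl-6-deoxy-2,3-di-O-(4-methoxybenzyl)-α-D-gluco-hept-6-enopyranosyl chloride | O=C(O/C=C/[C@H]1O[C@H](Cl)[C@H](OCc2ccc(OC)cc2)[C@@H](OCc2ccc(OC)cc2)[C@@H]1OC(=O)c1ccccc1)c1ccccc1
F6 | step 6 | phenyl (6E)-6,7-dideoxy-7-iodo-2,3-di-O-(4-methoxybenzyl)-1-thio-β-D-gluco-hept-6-enopyranoside | I/C=C/[C@H]1O[C@@H](Sc2ccccc2)[C@H](OCc2ccc(OC)cc2)[C@@H](OCc2ccc(OC)cc2)[C@@H]1O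
F7 | step 6 | phenyl (6E)-4-O-benzoyl-6,7-dideoxy-7-iodo-2,3-di-O-(4-methoxybenzyl)-1-thio-β-D-gluco-hept-6-enopyranoside | I/C=C/[C@H]1O[C@@H](Sc2ccccc2)[C@H](OCc2ccc(OC)cc2)[C@@H](OCc2ccc(OC)cc2)[C@@H]1OC(=O)c1ccccc1
A1 | direct plan | benzyl acetate | CC(=O)OCc1ccccc1
A2 | direct plan | [(5S,6R)-5,6-dihydroxycyclohexa-1,3-dien-1-yl]methyl acetate | O[C@H]1C=CC=C(COC(C)=O)[C@H]1O
A3 | direct plan | [(1S,2S,3S,6R)-2,3-dihydroxy-7-oxabicyclo[4.1.0]hept-4-en-1-yl]methyl acetate | O[C@H]1C=C[C@H]2O[C@@]2(COC(C)=O)[C@H]1O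
A4 | direct plan | cyclic sulfate (1,3,2-dioxathiolane 2,2-dioxide) of the cis-diol of A3 | O=S1(=O)O[C@H]2C=C[C@H]3O[C@@]3(COC(C)=O)[C@H]2O1
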